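The flavonol is cut at C3–C4 and C2=C3 of ring C. C3 is a single oxygen-bearing carbon flanked by two acyl-level carbons, C4 (attached to ring A) and C2 (attached to ring B), so it can come from an alkoxymethylene ylide. In the key step this ylide is C-acylated by a silyl salicylate and the resulting acylphosphorane then olefinates the neighbouring O-aroyl ester, closing the pyranone with O1 and O3 in place. The precursor is the tert-butyldimethylsilyl ester of a 2-aroyloxy-4,6-bis(benzyloxy)benzoic acid, assembled through an allyl ester. The 2-(trimethylsilyl)ethyl group on O3 is orthogonal to benzyl, which allows 3-O-acetylation before hydrogenolysis and sulfation.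

Key step: step 6

Remarks on the chemistry:
- The target has no stereocentre or other stereogenic element, so it is one achiral compound and no step has to control configuration.
- The target is drawn as the free tris(hydrogen sulfate). It should form as its pyridinium salt and is converted to the free acid by cold cation exchange. Aryl hydrogen sulfates are acid-labile, so the free acid should be used or re-salted at once.
- Compounds 4 and 9 are taken as commercial.

Step 1
Reactants: 1 2,4,6-trihydroxybenzoic acid
Product: 2 allyl 2,4,6-trihydroxybenzoate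
Conditions: allyl bromide (1.05 equiv), KHCO3 (1.1 equiv), DMF, rt
Reagents that add atoms: allyl bromide, C=CCBr
Why: Carboxylate O-alkylation (SN2): bicarbonate ionises only the strongly acidic carboxyl group, so the allyl ester should form at room temperature without the acid and heat that decarboxylate this acid and without etherifying the phenols.

Step 2
Reactants: 2 allyl 2,4,6-trihydroxybenzoate
Product: 3 allyl 2,4-bis(benzyloxy)-6-hydroxybenzoate
Conditions: BnBr (2.1 equiv), K2CO3, acetone, reflux
Reagents that add atoms: benzyl bromide, BrCc1ccccc1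
Why: Williamson ether synthesis: the 4-OH and one ortho OH are alkylated, whereas the remaining ortho OH is tied up in a hydrogen bond to the ester carbonyl and should stay free when two equivalents of benzyl bromide are used.

Step 3
Reactants: 3 allyl 2,4-bis(benzyloxy)-6-hydroxybenzoate; 4 3,4-bis(benzyloxy)benzoic acid
Product: 6 allyl 2,4-bis(benzyloxy)-6-{[3,4-bis(benzyloxy)benzoyl]oxy}benzoate, via 3,4-bis(benzyloxy)benzoyl chloride 5 (not isolated)
Conditions: 4, (COCl)2, DMF (cat.), CH2Cl2, 0 °C → rt, evaporate; then 3, Et3N, DMAP (cat.), CH2Cl2, 0 °C → rt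
Reagents that add atoms: none
Why: Acid chloride formation (Vilsmeier-type activation) and DMAP-catalysed O-acylation: nucleophilic catalysis overcomes the low reactivity of the chelated phenol, as in the aroylation of 2-hydroxy-4,6-dialkoxyaryl ketones, and no free carboxylic acid is present to form mixed anhydrides.

Step 4
Reactants: 6 allyl 2,4-bis(benzyloxy)-6-{[3,4-bis(benzyloxy)benzoyl]oxy}benzoate
Product: 7 2,4-bis(benzyloxy)-6-{[3,4-bis(benzyloxy)benzoyl]oxy}benzoic acid
Conditions: Pd(PPh3)4 (3 mol %), PhNHMe (2 equiv), THF, rt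
Reagents that add atoms: none
Why: Tsuji–Trost deallylation: Pd(0) ionises only the allyl ester and the π-allyl complex is intercepted by the weakly basic N-methylaniline, so the benzyl ethers and the aryl benzoate should be untouched and the hindered carboxyl group is freed without hydroxide.

Step 5
Reactants: 7 2,4-bis(benzyloxy)-6-{[3,4-bis(benzyloxy)benzoyl]oxy}benzoic acid
Product: 8 tert-butyldimethylsilyl 2,4-bis(benzyloxy)-6-{[3,4-bis(benzyloxy)benzoyl]oxy}benzoate
Conditions: TBSCl, imidazole, CH2Cl2, rt; hexane, filter, concentrate; used crude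
Reagents that add atoms: tert-butyldimethylsilyl chloride, CC(C)(C)[Si](C)(C)Cl
Why: O-Silylation of the carboxylic acid with a silyl chloride and imidazole: the carboxylate attacks silicon, which is insensitive to the ortho substituents, and non-aqueous isolation keeps the moisture-sensitive silyl ester intact for direct use.

Step 6
Reactants: 8 tert-butyldimethylsilyl 2,4-bis(benzyloxy)-6-{[3,4-bis(benzyloxy)benzoyl]oxy}benzoate; 9 {[2-(trimethylsilyl)ethoxy]methyl}triphenylphosphonium chloride
Product: 12 5,7-bis(benzyloxy)-2-[3,4-bis(benzyloxy)phenyl]-3-[2-(trimethylsilyl)ethoxy]chromen-4-one, via [2-(trimethylsilyl)ethoxy]methylenetriphenylphosphorane 10 (not isolated), via α-alkoxy acylphosphorane 11 (not isolated)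
Conditions: 9 (2.2 equiv), KHMDS (2.1 equiv), THF, −78 → 0 °C; add 8, −78 °C → rt; then PhMe, 110 °C
Reagents that add atoms: none
Why: Proposed new method: ylide 10 should attack the silyl ester carbonyl of 8 and expel silanolate (C-acylation, forming C3–C4), and the second equivalent of 10 (or the silanolate) deprotonates the resulting acylphosphonium ion to the keto-stabilised α-alkoxy ylide 11, whose carbanion carbon on heating adds to the adjacent aryl ester carbonyl, closes to an oxaphosphetane and loses triphenylphosphine oxide to form C2=C3. The closest known reaction type is the acylation of alkylidenephosphoranes by silyl esters of O-acyl- and O-aroylsalicylic acids followed by intramolecular Wittig olefination of the ester carbonyl to give 3-unsubstituted chromones and flavones; an oxygen substituent on the ylide carbon has not been tried in that setting, although it should raise the nucleophilicity of 11 towards the ester. Ring C closes by 6-exo-trig attack of C3 on the ester carbon that becomes C2, with the former phenol oxygen retained as O1 and the ylide oxygen as O3. No stereocentre is created and the new C2=C3 bond is endocyclic, so no geometrical question arises. The step needs chemoselective acylation at the silyl ester in the presence of the aryl benzoate: the silyl carboxylate is anhydride-like and twisted out of conjugation with ring A by its two ortho substituents, the aryl ester carbonyl is deactivated by the 3,4-dialkoxyphenyl donor, the tert-butyl group on silicon blocks attack at silicon, and 8 is added at −78 °C to the preformed ylide.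

Step 7
Reactants: 12 5,7-bis(benzyloxy)-2-[3,4-bis(benzyloxy)phenyl]-3-[2-(trimethylsilyl)ethoxy]chromen-4-one
Product: 13 5,7-bis(benzyloxy)-2-[3,4-bis(benzyloxy)phenyl]-3-hydroxychromen-4-one
Conditions: TBAF (1 M in THF), THF, 0 °C → rt; then AcOH
Reagents that add atoms: none
Why: Fluoride-induced β-elimination of a 2-(trimethylsilyl)ethyl ether (fluoride attacks silicon; ethylene and the well-stabilised flavonol 3-oxide are expelled): benzyl ethers are inert to fluoride, and a Lewis acid, which would endanger the peri 5-O-benzyl ether, is avoided.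

Step 8
Reactants: 13 5,7-bis(benzyloxy)-2-[3,4-bis(benzyloxy)phenyl]-3-hydroxychromen-4-one
Product: 14 5,7-bis(benzyloxy)-2-[3,4-bis(benzyloxy)phenyl]-4-oxochromen-3-yl acetate
Conditions: Ac2O, pyridine, DMAP (cat.), CH2Cl2, rt
Reagents that add atoms: acetic anhydride, CC(=O)OC(C)=O
Why: DMAP-catalysed acetylation (nucleophilic acyl substitution) of the only free hydroxyl group.

Step 9
Reactants: 14 5,7-bis(benzyloxy)-2-[3,4-bis(benzyloxy)phenyl]-4-oxochromen-3-yl acetate
Product: 15 2-(3,4-dihydroxyphenyl)-5,7-dihydroxy-4-oxochromen-3-yl acetate (quercetin 3-acetate)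
Conditions: H2 (1 atm), 10% Pd/C, THF–EtOAc, rt
Reagents that add atoms: none
Why: Catalytic hydrogenolysis of benzyl ethers: in a neutral aprotic solvent the enol acetate cannot be solvolysed and the tetrasubstituted, conjugated C2=C3 bond of the chromone is not normally reduced at 1 atm.

Step 10
Reactants: 15 2-(3,4-dihydroxyphenyl)-5,7-dihydroxy-4-oxochromen-3-yl acetate
Product: 16 target
Conditions: SO3·pyridine (ca. 12 equiv), DMF, rt; H2O, 0 °C; Sephadex LH-20; Dowex 50W (H+), 0 °C, lyophilise
Reagents that add atoms: sulfur trioxide–pyridine complex, O=S(=O)([O-])[n+]1ccccc1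
Why: Phenol O-sulfation with a sulfur trioxide–amine complex: the 7-, 3'- and 4'-hydroxyls are free phenols, whereas the 5-hydroxyl is held in a strong hydrogen bond to the C4 carbonyl and is the least nucleophilic, so it should survive a controlled excess at room temperature, and the neutral anhydrous medium should spare the 3-acetate.

Compound list
1 | 2,4,6-trihydroxybenzoic acid | O=C(O)c1c(O)cc(O)cc1O | starting material
2 | allyl 2,4,6-trihydroxybenzoate | C=CCOC(=O)c1c(O)cc(O)cc1O | intermediate
3 | allyl 2,4-bis(benzyloxy)-6-hydroxybenzoate | C=CCOC(=O)c1c(OCc2ccccc2)cc(OCc2ccccc2)cc1O | intermediate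
4 | 3,4-bis(benzyloxy)benzoic acid | O=C(O)c1ccc(OCc2ccccc2)c(OCc2ccccc2)c1 | starting material
5 | 3,4-bis(benzyloxy)benzoyl chloride | O=C(Cl)c1ccc(OCc2ccccc2)c(OCc2ccccc2)c1 | intermediate (not isolated)
6 | allyl 2,4-bis(benzyloxy)-6-{[3,4-bis(benzyloxy)benzoyl]oxy}benzoate | C=CCOC(=O)c1c(OCc2ccccc2)cc(OCc2ccccc2)cc1OC(=O)c1ccc(OCc2ccccc2)c(OCc2ccccc2)c1 | intermediate
7 | 2,4-bis(benzyloxy)-6-{[3,4-bis(benzyloxy)benzoyl]oxy}benzoic acid | O=C(O)c1c(OCc2ccccc2)cc(OCc2ccccc2)cc1OC(=O)c1ccc(OCc2ccccc2)c(OCc2ccccc2)c1 | intermediate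
8 | tert-butyldimethylsilyl 2,4-bis(benzyloxy)-6-{[3,4-bis(benzyloxy)benzoyl]oxy}benzoate | CC(C)(C)[Si](C)(C)OC(=O)c1c(OCc2ccccc2)cc(OCc2ccccc2)cc1OC(=O)c1ccc(OCc2ccccc2)c(OCc2ccccc2)c1 | intermediate (key-step precursor)
9 | {[2-(trimethylsilyl)ethoxy]methyl}triphenylphosphonium chloride | C[Si](C)(C)CCOC[P+](c1ccccc1)(c1ccccc1)c1ccccc1.[Cl-] | starting material
10 | [2-(trimethylsilyl)ethoxy]methylenetriphenylphosphorane | C[Si](C)(C)CCOC=P(c1ccccc1)(c1ccccc1)c1ccccc1 | intermediate (not isolated)
11 | 3,5-bis(benzyloxy)-2-{2-[2-(trimethylsilyl)ethoxy]-2-(triphenylphosphoranylidene)acetyl}phenyl 3,4-bis(benzyloxy)benzoate (α-alkoxy acylphosphorane) | C[Si](C)(C)CCOC(=P(c1ccccc1)(c1ccccc1)c1ccccc1)C(=O)c1c(OCc2ccccc2)cc(OCc2ccccc2)cc1OC(=O)c1ccc(OCc2ccccc2)c(OCc2ccccc2)c1 | intermediate (not isolated)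
12 | 5,7-bis(benzyloxy)-2-[3,4-bis(benzyloxy)phenyl]-3-[2-(trimethylsilyl)ethoxy]chromen-4-one | C[Si](C)(C)CCOc1c(-c2ccc(OCc3ccccc3)c(OCc3ccccc3)c2)oc2cc(OCc3ccccc3)cc(OCc3ccccc3)c2c1=O | intermediate (key-step product)
13 | 5,7-bis(benzyloxy)-2-[3,4-bis(benzyloxy)phenyl]-3-hydroxychromen-4-one | O=c1c(O)c(-c2ccc(OCc3ccccc3)c(OCc3ccccc3)c2)oc2cc(OCc3ccccc3)cc(OCc3ccccc3)c12 | intermediate
14 | 5,7-bis(benzyloxy)-2-[3,4-bis(benzyloxy)phenyl]-4-oxochromen-3-yl acetate | CC(=O)Oc1c(-c2ccc(OCc3ccccc3)c(OCc3ccccc3)c2)oc2cc(OCc3ccccc3)cc(OCc3ccccc3)c2c1=O | intermediate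
15 | 2-(3,4-dihydroxyphenyl)-5,7-dihydroxy-4-oxochromen-3-yl acetate (quercetin 3-acetate) | CC(=O)Oc1c(-c2ccc(O)c(O)c2)oc2cc(O)cc(O)c2c1=O | intermediate
16 | target | CC(=O)Oc1c(-c2ccc(OS(=O)(=O)O)c(OS(=O)(=O)O)c2)oc2cc(OS(=O)(=O)O)cc(O)c2c1=O | target

Total step count: 10. Longest linear sequence: 10 steps (1 → 2 → 3 → 6 → 7 → 8 → 12 → 13 → 14 → 15 → 16).

Steps most likely to fail

Step 6. The ylide may add to the aryl benzoate carbonyl instead of the doubly ortho-flanked silyl ester, which would break the O1–C2 link. The thermally fragile alkoxy ylide may also decay before it is acylated, and the tetrasubstituted ylide 11 may olefinate the electron-rich ester only slowly. The fallback uses known chemistry: ring C is built by Baker–Venkataraman rearrangement and O3 is introduced afterwards by oxidation. It sets out from 4, which is converted to 5 as in step 3. Chloride 5 acylates commercial 1-[2,4-bis(benzyloxy)-6-hydroxyphenyl]ethanone (CC(=O)c1c(O)cc(OCc2ccccc2)cc1OCc1ccccc1) with Et3N and DMAP in CH2Cl2 to give 2-acetyl-3,5-bis(benzyloxy)phenyl 3,4-bis(benzyloxy)benzoate F1. KOH in pyridine at 50 °C should move the aroyl group to carbon and give 1-[2,4-bis(benzyloxy)-6-hydroxyphenyl]-3-[3,4-bis(benzyloxy)phenyl]propane-1,3-dione F2. Catalytic TsOH in toluene at reflux should cyclodehydrate it to 5,7-bis(benzyloxy)-2-[3,4-bis(benzyloxy)phenyl]chromen-4-one F3. Dimethyldioxirane in acetone/CH2Cl2 at 0 °C should epoxidise C2=C3 to the racemic, cis-fused flavone 2,3-epoxide F4, which a trace of TsOH isomerises to the 3-hydroxyflavone. The fallback comes back to the route at 13, so step 7 is not needed and step 8 follows.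

Step 10. Sulfation may stop short at the 3'-hydroxyl once the neighbouring 4'-sulfate is in place, while forcing it may sulfate the 5-hydroxyl. The 3-acetate may also be lost by pyridine-mediated acyl transfer or by hydrolysis during aqueous ion exchange. The fallback moves the acetylation to the end, so the labile ester never sees the sulfation. It sets out from 12. Hydrogenolysis (H2, Pd/C, THF) should give 5,7-dihydroxy-2-(3,4-dihydroxyphenyl)-3-[2-(trimethylsilyl)ethoxy]chromen-4-one F5. Its robust 3-ether tolerates forcing sulfation (SO3·NMe3, Et3N, DMF, 50 °C) to 3-O-[2-(trimethylsilyl)ethyl]quercetin 7,3',4'-tris(hydrogen sulfate) F6. TBAF in THF then frees the 3-hydroxyl to give quercetin 7,3',4'-tris(hydrogen sulfate) F7. Acetylation with Ac2O (1.1 equiv) in pyridine at 0 °C should occur at the 3-hydroxyl and leave the chelated 5-hydroxyl alone. The fallback comes back to the route at 16.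

Step 2. Partial benzylation may run on to the tri-O-benzyl ether or benzylate the phloroglucinol ring at carbon, so the three phenols are not cleanly differentiated. The fallback fixes the free ortho oxygen by ring structure. It sets out from 1. Acetone, TFAA and TFA (0 °C → rt) should give 5,7-dihydroxy-2,2-dimethyl-4H-1,3-benzodioxin-4-one F8. Exhaustive benzylation (BnBr, K2CO3, DMF, 60 °C) should give 5,7-bis(benzyloxy)-2,2-dimethyl-4H-1,3-benzodioxin-4-one F9. Sodium allyloxide (allyl alcohol, NaH, THF, 0 °C → rt) opens the dioxinone at the carbonyl, releases the masked phenol and forms the allyl ester. The fallback comes back to the route at 3.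

Further compounds
F1 | step 6 | 2-acetyl-3,5-bis(benzyloxy)phenyl 3,4-bis(benzyloxy)benzoate | CC(=O)c1c(OCc2ccccc2)cc(OCc2ccccc2)cc1OC(=O)c1ccc(OCc2ccccc2)c(OCc2ccccc2)c1
F2 | step 6 | 1-[2,4-bis(benzyloxy)-6-hydroxyphenyl]-3-[3,4-bis(benzyloxy)phenyl]propane-1,3-dione | O=C(CC(=O)c1ccc(OCc2ccccc2)c(OCc2ccccc2)c1)c1c(O)cc(OCc2ccccc2)cc1OCc1ccccc1
F3 | step 6 | 5,7-bis(benzyloxy)-2-[3,4-bis(benzyloxy)phenyl]chromen-4-one | O=c1cc(-c2ccc(OCc3ccccc3)c(OCc3ccccc3)c2)oc2cc(OCc3ccccc3)cc(OCc3ccccc3)c12
F4 | step 6 | 4,6-bis(benzyloxy)-1a-[3,4-bis(benzyloxy)phenyl]-1a,7a-dihydro-7H-oxireno[2,3-b]chromen-7-one (racemic, cis-fused; one enantiomer drawn) | O=C1c2c(OCc3ccccc3)cc(OCc3ccccc3)cc2O[C@]2(c3ccc(OCc4ccccc4)c(OCc4ccccc4)c3)O[C@H]12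
F5 | step 10 | 5,7-dihydroxy-2-(3,4-dihydroxyphenyl)-3-[2-(trimethylsilyl)ethoxy]chromen-4-one | C[Si](C)(C)CCOc1c(-c2ccc(O)c(O)c2)oc2cc(O)cc(O)c2c1=O
F6 | step 10 | 3-O-[2-(trimethylsilyl)ethyl]quercetin 7,3',4'-tris(hydrogen sulfate) | C[Si](C)(C)CCOc1c(-c2ccc(OS(=O)(=O)O)c(OS(=O)(=O)O)c2)oc2cc(OS(=O)(=O)O)cc(O)c2c1=O
F7 | step 10 | quercetin 7,3',4'-tris(hydrogen sulfate) | O=c1c(O)c(-c2ccc(OS(=O)(=O)O)c(OS(=O)(=O)O)c2)oc2cc(OS(=O)(=O)O)cc(O)c12
F8 | step 2 | 5,7-dihydroxy-2,2-dimethyl-4H-1,3-benzodioxin-4-one | CC1(C)OC(=O)c2c(O)cc(O)cc2O1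
F9 | step 2 | 5,7-bis(benzyloxy)-2,2-dimethyl-4H-1,3-benzodioxin-4-one | CC1(C)OC(=O)c2c(OCc3ccccc3)cc(OCc3ccccc3)cc2O1
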